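(The data come from a simulation with made-up constants, noise included.)

In the green run at 5.00 h the mono adduct reads 17.0%, less than the 43.6% of starting material gone, so you must ask where the rest went.

common to all: starting material 0.98 M; reagent 1.18 M; capture agent 0.294 M
- green: the very flask that is asked about, followed so far
- flask: time 10 h

green run (percent of the starting material charged)

| time / h | starting material / % | mono adduct / % | bis adduct / % |
|---|---|---|---|
| 0.667 | 90.9 | 8.2 | 1.0 |
| 2.00 | 76.5 | 14.9 | 3.3 |
| 3.00 | 68.7 | 15.9 | 5.9 |
| 5.00 | 56.4 | 17.0 | 9.6 |

(each reading ± 0.3 percentage points)

- for by-product the crystals are counted in
- as a solid, counted per litre of solution: crystals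
- what may be going on: starting material + reagent -> mono adduct + by-product; mono adduct + capture agent -> trapped intermediate; crystals <-> by-product; reagent + mono adduct -> bis adduct + by-product

- how much starting material there is at 10 h, in percent of the starting material charged
- how much mono adduct there is at 10 h, in percent of the starting material charged
- how much bis adduct there is at 10 h, in percent of the starting material charged

- Take the main step alone: you expect 43.6% of mono adduct at that time, and the reading falls short of it.
- Add the step from mono adduct and reagent: bis adduct accounts for 9.6%, and a gap of 17.0% remains.
- Add the trap: you read that gap as trapped intermediate, and the capture agent charged equals 30.0% of the starting material charged. By-product enters no listed step as a reactant except the exchange with the crystals, so I reckon without the crystals.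
- Both steps take mono adduct, so I assume each runs in proportion to its partner. Then trapped gained per bis gained equals a constant times c/b, where c and b are the fractions of capture agent and reagent left.
- From 2.00 h, where the gap is 5.30%, to 5.00 h, the green run gains 1.86 trapped per bis, at mean fractions c = 62.8% and b = 66.8%.
- This gives the opening split, trapped gained per bis gained with both partners at full charge, a selectivity factor for these two charges, of 1.97, which is a reading and carries the scatter of the green run.
- In the green run at 5.00 h I reckon c = 43.3% and b = 55.8%, so the split is 1.53, and I commit to its falling from there.
- The forecast gives starting material 40.2% (38.2% to 42.2%), mono adduct 17.2% (15.5% to 19.5%) and bis adduct 17% (15.3% to 18.8%), holding that “trapping must fade as it is used up”.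
- The flask gives starting material 40.0%, mono adduct 17.1% and bis adduct 17.2%, each inside the forecast's range.

    starting material + reagent → mono adduct + by-product (k = 0.130 M⁻¹ h⁻¹)
    mono adduct + capture agent → trapped intermediate (k = 1.30 M⁻¹ h⁻¹)
    crystals ⇌ by-product, rate k3*(cs3 - [by-product]) while solid is left; crystals form when [by-product] > cs3 (solubility = 0.0540 M, k = 8.10 h⁻¹)
    reagent + mono adduct → bis adduct + by-product (k = 0.170 M⁻¹ h⁻¹)

With the other charges and the time held, bis adduct has moved 5 points at reagent charges of 0.965 M and 1.38 M, which puts it outside the forecast's range. In this flask at 10 h, with c = 14% and b = 36%, the opening split times c/b gives 0.791. The neighbour flask with 0.24 M of starting material keeps both partner charges and ends with c = 66% and b = 80%. Its split therefore runs from 1.97 to 1.63, with a midpoint of 1.80. That neighbour flask holds 41.0% trapped intermediate against 23.1% bis adduct, 1.77 to one.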